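**Assumption:** Enantiopure (2S)-naringenin (1) is purchased. It is cheap and citrus-derived. Its only stereocenter, C2, is carried through untouched, and only mild bases and neutral or weakly acidic conditions are used. Chiral HPLC is run on 7 and on the final product to confirm ee.

## Retrosynthesis
- Sigmoidin B is 5'-prenyl-eriodictyol. Its catechol comes from ortho-oxygenation of a 3'-prenylnaringenin derivative (IBX to the o-quinone, then reduction), with the 7-OH masked as a benzyl ether.
- The aryl–prenyl C–C bond is made by an aromatic Claisen [3,3] rearrangement of a 4'-O-(1,1-dimethylallyl) ether, which is prepared from the 1,1-dimethylpropargyl ether by Lindlar reduction.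
- No ring is formed. The chromanone, the A and B rings and the (2S) center all come intact from (S)-naringenin (1).
- Order of events: protect 7-OH, make the tertiary propargyl ether, reduce it to the alkene, Claisen, o-oxygenation, reduction of the quinone, deprotect.

## Route

**Step 1**
Reactants: 1 (2S)-naringenin; 2 benzyl bromide
Product: 3 (2S)-7-O-benzylnaringenin
Conditions: BnBr (1.0 equiv), K2CO3, KI (cat.), acetone, 45 °C
Reagents that add atoms: benzyl bromide, BrCc1ccccc1
Why: The 7-OH is the most acidic phenol (para to the C=O). The 5-OH is chelated to the carbonyl and the 4'-OH is less acidic, so one equivalent of BnBr gives 7-O-selective Williamson alkylation. C2 is untouched, and the mild base avoids ring-opening to the chalcone.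

**Step 2**
Reactants: 3; 4 3-chloro-3-methylbut-1-yne
Product: 5 (2S)-7-O-benzyl-4'-O-(2-methylbut-3-yn-2-yl)naringenin
Conditions: 4 (3 equiv), K2CO3, KI, CuI (cat.), acetone, 45 °C
Reagents that add atoms: 3-chloro-3-methylbut-1-yne, C#CC(C)(C)Cl
Why: Cu(I)-catalysed propargylic etherification of the only free, non-chelated phenol (4'-OH). It installs the tertiary carbon that becomes the CMe2 terminus of the prenyl group.

**Step 3**
Reactants: 5
Product: 6 (2S)-7-O-benzyl-4'-O-(2-methylbut-3-en-2-yl)naringenin
Conditions: H2 (1 atm), Lindlar catalyst, quinoline, EtOAc, rt, stop at full conversion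
Reagents that add atoms: none (H2 adds only hydrogen)
Why: Lindlar semihydrogenation converts the terminal alkyne to the terminal alkene. The benzyl ether, aryl ketone and C2 stereocenter are unaffected.

**Step 4 (key step)**
Reactants: 6
Product: 7 (2S)-7-O-benzyl-3'-prenylnaringenin, i.e. (2S)-7-benzyloxy-5,4'-dihydroxy-3'-prenylflavanone
Conditions: PhNEt2, 130 °C, sealed tube, N2
Reagents that add atoms: none
Why: Aromatic Claisen [3,3] rearrangement. The chair transition state of the aryl 1,1-dimethylallyl ether joins the ortho carbon (C3') to the terminal vinyl CH2, and the double bond shifts to give the normal prenyl group. Tautomerisation of the dienone restores the phenol. C2 is not involved, and the weakly basic aniline solvent suppresses acid-mediated ionisation and chromane formation.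

**Step 5**
Reactants: 7; 8 IBX (2-iodoxybenzoic acid)
Product: 9 (2S)-7-O-benzylsigmoidin B 3',4'-o-quinone
Conditions: IBX (1.3 equiv), DMF, rt, 1 h; crude quinone used directly in step 6 in the same flask
Reagents that add atoms: IBX, O=C1c2ccccc2I(=O)(O)O1 (delivers the new O)
Why: IBX oxygenates the phenol regioselectively at its free ortho position (C5') by oxygen delivery from the aryl-IBX ester. The prenyl group blocks the other ortho position, and the prenyl alkene and the chelated 5-OH are not oxidised. This gives the o-quinone 9, and C2 is untouched.

**Step 6**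
Reactants: 9
Product: 10 (2S)-7-O-benzylsigmoidin B
Conditions: Na2S2O4 (aq.), THF/H2O, rt, 10 min
Reagents that add atoms: none (dithionite only supplies the two hydrogens of the catechol)
Why: Dithionite reduces the o-quinone to the catechol, a mild two-electron reduction that leaves the benzyl ether, prenyl alkene, ketone and C2 unchanged.

**Step 7**
Reactants: 10
Product: 11 sigmoidin B
Conditions: BCl3 (5 equiv), pentamethylbenzene (3 equiv), CH2Cl2, −78 °C, 1 h; MeOH quench
Reagents that add atoms: none
Why: Lewis-acid O-debenzylation with a cation scavenger, used because hydrogenolysis would reduce the prenyl alkene. The low temperature and the scavenger protect the prenyl group and chromanone, and C2 is not touched.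

## Compound list
1 | (2S)-naringenin | Oc1ccc(cc1)[C@@H]2CC(=O)c3c(O)cc(O)cc3O2 | starting material
2 | benzyl bromide | BrCc1ccccc1 | starting material
3 | (2S)-7-O-benzylnaringenin | Oc1ccc(cc1)[C@@H]2CC(=O)c3c(O)cc(OCc4ccccc4)cc3O2 | intermediate
4 | 3-chloro-3-methylbut-1-yne | C#CC(C)(C)Cl | starting material
5 | (2S)-7-O-benzyl-4'-O-(2-methylbut-3-yn-2-yl)naringenin | CC(C)(C#C)Oc1ccc(cc1)[C@@H]2CC(=O)c3c(O)cc(OCc4ccccc4)cc3O2 | intermediate
6 | (2S)-7-O-benzyl-4'-O-(2-methylbut-3-en-2-yl)naringenin | C=CC(C)(C)Oc1ccc(cc1)[C@@H]2CC(=O)c3c(O)cc(OCc4ccccc4)cc3O2 | intermediate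
7 | (2S)-7-O-benzyl-3'-prenylnaringenin | CC(C)=CCc1cc(ccc1O)[C@@H]2CC(=O)c3c(O)cc(OCc4ccccc4)cc3O2 | intermediate
8 | IBX (2-iodoxybenzoic acid) | O=C1c2ccccc2I(=O)(O)O1 | starting material
9 | (2S)-7-O-benzylsigmoidin B 3',4'-o-quinone | CC(C)=CCC1=CC(=CC(=O)C1=O)[C@@H]2CC(=O)c3c(O)cc(OCc4ccccc4)cc3O2 | intermediate
10 | (2S)-7-O-benzylsigmoidin B | CC(C)=CCc1cc(cc(O)c1O)[C@@H]2CC(=O)c3c(O)cc(OCc4ccccc4)cc3O2 | intermediate
11 | sigmoidin B | CC(C)=CCc1cc(cc(O)c1O)[C@@H]2CC(=O)c3c(O)cc(O)cc3O2 | target

**Total steps:** 7. **Longest linear sequence:** 7.

## Three steps most likely to fail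
1. **Step 4 (Claisen of the tertiary allyl ether).** Ionisation, [1,3] shifts, chromane formation or thermal racemisation at C2 may compete.
   Fallback: in step 2 use allyl bromide (K2CO3, acetone) instead of the chloroalkyne and skip step 3. Run a short, hot allyl Claisen (PhNEt2, microwave, about 190 °C) to give the 3'-allyl phenol. Then convert allyl to prenyl by cross-metathesis with 2-methylbut-2-ene (Grubbs II). This replaces the labile tertiary ether with a robust primary allyl ether and installs the prenyl CMe2 terminus by metathesis.
2. **Step 5 (IBX hydroxylation).** The electron-rich A ring or the 5-OH may be over-oxidised, or the quinone may decompose before reduction.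
   Fallback: ortho-formylate 7 at C5' (MgCl2, Et3N, paraformaldehyde, then mild Dakin-type oxidation or mCPBA followed by mild formate methanolysis). This replaces direct C–H oxygenation with a formyl-to-phenol conversion.
3. **Step 7 (BCl3 debenzylation).** The prenyl group may add HCl or cyclise to a chromane, and the catechol may bind boron and lower the yield.
   Fallback: protect the 7-OH as a PMB ether in step 1 instead of benzyl, and remove it at the end with TFA and anisole at 0 °C, which avoids strong boron Lewis acids.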